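**Retrosynthetic overview**

- Target 16 comes from bis-chromene 15 by one hydrogenation, and 15 comes from bis(propargyl) ether 11 by a twofold aryl propargyl ether Claisen / [1,5]-hydrogen shift / oxa-6π cascade that makes both aryl–C4 bonds and both O1–C2 bonds.
- Feature used: in each chroman the ring oxygen O1 (on C8a) lies para to the carbon substituent at C6 (the ketone carbon on the dihydroxychroman, the CH2CH2 chain on the other) and C4 is attached at the ortho carbon C4a. Before annulation each benzene ring is therefore symmetric about its O–C(para) axis with two equivalent ortho C–H sites, and benzyl ethers on the two oxygens flanking the ketone leave the para oxygen as the only one that can close the pyran.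
- 11 comes from chalcone 9 by an alkyne-tolerant 1,4-reduction, and 9 from ketone 7 and aldehyde 3 by Claisen–Schmidt condensation. The halves are etherified separately (4 → 5 → 7 and 1 → 3), because etherifying the intact tetraphenolic dihydrochalcone would not distinguish the ring B phenol from the free, more acidic ortho hydroxyl of the acylphloroglucinol (ring A).
- Ring order: no ring is made before step 6; there the pyran on ring A (phloroglucinol ring) closes first and the pyran on ring B (para-substituted ring) second, in one operation.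

Key step: step 6

Remark: 2',4',6'-trihydroxyacetophenone (4) is sold as its monohydrate and is counted here as the anhydrous compound; the target has no stereocentre and aldol adduct 8 is racemic.

**Route**

Step 1
Reactants: 1 4-hydroxybenzaldehyde; 2 3-chloro-3-methylbut-1-yne
Product: 3 4-[(2-methylbut-3-yn-2-yl)oxy]benzaldehyde
Conditions: 2 (1.3 equiv), DBU (1.4 equiv), CuCl2·2H2O (cat.), MeCN, 0 °C to rt
Reagents that add atoms: 3-chloro-3-methylbut-1-yne (2), CC(C)(Cl)C#C
Why: Copper-catalysed propargylic O-alkylation of a phenol, in which the copper acetylide of 2 loses chloride and the phenoxide adds at the tertiary carbon, should give the aryl 1,1-dimethylpropargyl ether with the aldehyde untouched.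

Step 2
Reactants: 4 1-(2,4,6-trihydroxyphenyl)ethanone; 2 3-chloro-3-methylbut-1-yne
Product: 5 1-[2,6-dihydroxy-4-[(2-methylbut-3-yn-2-yl)oxy]phenyl]ethanone
Conditions: 2 (1.05 equiv), DBU (1.1 equiv), CuCl2·2H2O (cat.), MeCN, −5 to 0 °C
Reagents that add atoms: 3-chloro-3-methylbut-1-yne (2), CC(C)(Cl)C#C
Why: The same copper-catalysed propargylic O-alkylation should be site-selective because one equivalent of base ionises only the hydroxyl para to the acetyl group, which is the most acidic and least hindered, while the two ortho hydroxyls are flanked by the acyl group and one of them is hydrogen-bonded to it.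

Step 3
Reactants: 5 1-[2,6-dihydroxy-4-[(2-methylbut-3-yn-2-yl)oxy]phenyl]ethanone; 6 benzyl bromide
Product: 7 1-[2,6-bis(benzyloxy)-4-[(2-methylbut-3-yn-2-yl)oxy]phenyl]ethanone
Conditions: BnBr (2.5 equiv), Cs2CO3 (3 equiv), DMF, rt to 40 °C
Reagents that add atoms: benzyl bromide (6), BrCc1ccccc1
Why: Williamson ether synthesis with caesium phenoxides in DMF should benzylate both ortho hydroxyls, the chelated one included, at a temperature far below the onset of the propargyl Claisen rearrangement and with a base too weak to touch the alkyne or the methyl ketone.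

Step 4
Reactants: 7 1-[2,6-bis(benzyloxy)-4-[(2-methylbut-3-yn-2-yl)oxy]phenyl]ethanone; 3 4-[(2-methylbut-3-yn-2-yl)oxy]benzaldehyde
Product: 9 (2E)-1-[2,6-bis(benzyloxy)-4-[(2-methylbut-3-yn-2-yl)oxy]phenyl]-3-[4-[(2-methylbut-3-yn-2-yl)oxy]phenyl]prop-2-en-1-one, via aldol adduct 8 (not isolated)
Conditions: KOH (aq.), EtOH/THF, rt
Reagents that add atoms: none
Why: Claisen–Schmidt condensation of a methyl ketone with a non-enolisable aldehyde, followed by E1cB loss of water from aldol 8, should give the thermodynamically preferred E enone, as is usual for 2,4,6-trialkoxyacetophenones, and hydroxide at room temperature leaves the ethers and terminal alkynes alone.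

Step 5
Reactants: 9 (2E)-1-[2,6-bis(benzyloxy)-4-[(2-methylbut-3-yn-2-yl)oxy]phenyl]-3-[4-[(2-methylbut-3-yn-2-yl)oxy]phenyl]prop-2-en-1-one
Product: 11 1-[2,6-bis(benzyloxy)-4-[(2-methylbut-3-yn-2-yl)oxy]phenyl]-3-[4-[(2-methylbut-3-yn-2-yl)oxy]phenyl]propan-1-one, via boron enolate 10 (not isolated)
Conditions: catecholborane (1.5 equiv), THF, 0 °C to rt; then H2O
Reagents that add atoms: none
Why: Uncatalysed conjugate reduction of an s-cis enone by catecholborane delivers hydride to the β-carbon through a six-membered transition state to give the Z boron enolate 10, which is hydrolysed to the saturated ketone on work-up, while unactivated terminal alkynes are hydroborated by this reagent only on heating and benzyl ethers are inert.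

Step 6
Reactants: 11 1-[2,6-bis(benzyloxy)-4-[(2-methylbut-3-yn-2-yl)oxy]phenyl]-3-[4-[(2-methylbut-3-yn-2-yl)oxy]phenyl]propan-1-one
Product: 15 1-[5,7-bis(benzyloxy)-2,2-dimethyl-2H-chromen-6-yl]-3-(2,2-dimethyl-2H-chromen-6-yl)propan-1-one, via ring A allenylphenol 12 (not isolated), via mono-chromene ether 13 (not isolated), via ring B allenylphenol 14 (not isolated)
Conditions: PhNEt2 (dilute), 200 °C, argon
Reagents that add atoms: none
Why: Each aryl 1,1-dimethylpropargyl ether should undergo a thermal [3,3] sigmatropic (aryl propargyl Claisen) shift of the alkyne terminus to an ortho carbon, the 6-allenylcyclohexadienone enolises to an ortho-allenylphenol (12 on ring A, 14 on ring B), a [1,5]-hydrogen shift from the phenolic oxygen to the central allene carbon gives an ortho-quinone methide, and oxa-6π electrocyclisation re-forms the O1–C2 bond. The closest known reaction type is the thermal conversion of aryl 1,1-dimethylpropargyl ethers into 2,2-dimethyl-2H-chromenes in N,N-diethylaniline, run here at two sites of one molecule. Both pyran rings close by thermal disrotatory six-electron electrocyclisation of a cis-dienone (formally a 6-endo attack of oxygen on the CMe2 terminus), the ring A pyran first because its ether sits on the more electron-rich trioxygenated ring (giving 13), the ring B pyran second. No stereocentre is formed. The step needs ortho regioselectivity and closure on the right oxygen: in both rings the para position is occupied (ketone carbon or CH2CH2 chain) and the two ortho C–H sites are equivalent by local symmetry, and on ring A the two oxygens flanking the ketone are benzylated, so the only O–H that can feed the hydrogen shift is the one released para to the ketone. The gem-dimethyl group speeds the sigmatropic shift and disfavours the competing benzofuran closure, and the weakly basic amine solvent suppresses acid-induced polymerisation of the chromenes.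

Step 7
Reactants: 15 1-[5,7-bis(benzyloxy)-2,2-dimethyl-2H-chromen-6-yl]-3-(2,2-dimethyl-2H-chromen-6-yl)propan-1-one
Product: 16 1-(5,7-dihydroxy-2,2-dimethyl-3,4-dihydro-2H-chromen-6-yl)-3-(2,2-dimethyl-3,4-dihydro-2H-chromen-6-yl)propan-1-one
Conditions: H2 (1 atm), 10% Pd/C, EtOAc/MeOH, rt
Reagents that add atoms: none
Why: Heterogeneous catalytic hydrogenation should saturate both styrene-like C3=C4 bonds and hydrogenolyse both aryl benzyl ethers in one operation, while the ketone, first twisted and hindered by two ortho benzyloxy groups and then chelated by two ortho hydroxyls, resists reduction, as in the routine hydrogenation of benzylated chalcones to dihydrochalcones.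

**Compound list**

1 | 4-hydroxybenzaldehyde | O=Cc1ccc(O)cc1 | starting material
2 | 3-chloro-3-methylbut-1-yne | CC(C)(Cl)C#C | starting material
3 | 4-[(2-methylbut-3-yn-2-yl)oxy]benzaldehyde | C#CC(C)(C)Oc1ccc(C=O)cc1 | intermediate
4 | 1-(2,4,6-trihydroxyphenyl)ethanone | CC(=O)c1c(O)cc(O)cc1O | starting material
5 | 1-[2,6-dihydroxy-4-[(2-methylbut-3-yn-2-yl)oxy]phenyl]ethanone | CC(=O)c1c(O)cc(OC(C)(C)C#C)cc1O | intermediate
6 | benzyl bromide | BrCc1ccccc1 | starting material
7 | 1-[2,6-bis(benzyloxy)-4-[(2-methylbut-3-yn-2-yl)oxy]phenyl]ethanone | CC(=O)c1c(OCc2ccccc2)cc(OC(C)(C)C#C)cc1OCc1ccccc1 | intermediate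
8 | 1-[2,6-bis(benzyloxy)-4-[(2-methylbut-3-yn-2-yl)oxy]phenyl]-3-hydroxy-3-[4-[(2-methylbut-3-yn-2-yl)oxy]phenyl]propan-1-one (racemic aldol adduct; not isolated) | C#CC(C)(C)Oc1ccc(C(O)CC(=O)c2c(OCc3ccccc3)cc(OC(C)(C)C#C)cc2OCc2ccccc2)cc1 | intermediate
9 | (2E)-1-[2,6-bis(benzyloxy)-4-[(2-methylbut-3-yn-2-yl)oxy]phenyl]-3-[4-[(2-methylbut-3-yn-2-yl)oxy]phenyl]prop-2-en-1-one | C#CC(C)(C)Oc1ccc(/C=C/C(=O)c2c(OCc3ccccc3)cc(OC(C)(C)C#C)cc2OCc2ccccc2)cc1 | intermediate
10 | 2-[[(1Z)-1-[2,6-bis(benzyloxy)-4-[(2-methylbut-3-yn-2-yl)oxy]phenyl]-3-[4-[(2-methylbut-3-yn-2-yl)oxy]phenyl]prop-1-en-1-yl]oxy]-1,3,2-benzodioxaborole (boron enolate; not isolated) | C#CC(C)(C)Oc1ccc(C/C=C(\OB2Oc3ccccc3O2)c2c(OCc3ccccc3)cc(OC(C)(C)C#C)cc2OCc2ccccc2)cc1 | intermediate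
11 | 1-[2,6-bis(benzyloxy)-4-[(2-methylbut-3-yn-2-yl)oxy]phenyl]-3-[4-[(2-methylbut-3-yn-2-yl)oxy]phenyl]propan-1-one | C#CC(C)(C)Oc1ccc(CCC(=O)c2c(OCc3ccccc3)cc(OC(C)(C)C#C)cc2OCc2ccccc2)cc1 | intermediate
12 | 1-[2,6-bis(benzyloxy)-4-hydroxy-3-(3-methylbuta-1,2-dien-1-yl)phenyl]-3-[4-[(2-methylbut-3-yn-2-yl)oxy]phenyl]propan-1-one (not isolated) | C#CC(C)(C)Oc1ccc(CCC(=O)c2c(OCc3ccccc3)cc(O)c(C=C=C(C)C)c2OCc2ccccc2)cc1 | intermediate
13 | 1-[5,7-bis(benzyloxy)-2,2-dimethyl-2H-chromen-6-yl]-3-[4-[(2-methylbut-3-yn-2-yl)oxy]phenyl]propan-1-one (not isolated) | C#CC(C)(C)Oc1ccc(CCC(=O)c2c(OCc3ccccc3)cc3OC(C)(C)C=Cc3c2OCc2ccccc2)cc1 | intermediate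
14 | 1-[5,7-bis(benzyloxy)-2,2-dimethyl-2H-chromen-6-yl]-3-[4-hydroxy-3-(3-methylbuta-1,2-dien-1-yl)phenyl]propan-1-one (not isolated) | CC(C)=C=Cc1cc(CCC(=O)c2c(OCc3ccccc3)cc3OC(C)(C)C=Cc3c2OCc2ccccc2)ccc1O | intermediate
15 | 1-[5,7-bis(benzyloxy)-2,2-dimethyl-2H-chromen-6-yl]-3-(2,2-dimethyl-2H-chromen-6-yl)propan-1-one | CC1(C)C=Cc2cc(CCC(=O)c3c(OCc4ccccc4)cc4OC(C)(C)C=Cc4c3OCc3ccccc3)ccc2O1 | intermediate
16 | 1-(5,7-dihydroxy-2,2-dimethyl-3,4-dihydro-2H-chromen-6-yl)-3-(2,2-dimethyl-3,4-dihydro-2H-chromen-6-yl)propan-1-one | CC1(C)CCc2cc(CCC(=O)c3c(O)cc4c(c3O)CCC(C)(C)O4)ccc2O1 | target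

**Step count**

Total step count: 7.
Longest linear sequence: 6 steps (4 → 5 → 7 → 9 → 11 → 15 → 16, steps 2 to 7).

**Steps most likely to fail**

Step 6 (key step). The two ethers rearrange at different rates, so driving the slower ring B ether to completion exposes the ring A chromene formed first to prolonged heating. That invites thermal polymerisation through the ortho-quinone methide and partial loss of benzyl groups. The fallback runs each cascade on its own half before the halves are joined. It sets out from 3 and 7 and comes back to the route at 16. Heating aldehyde 3 in PhNEt2 should give 2,2-dimethyl-2H-chromene-6-carbaldehyde F1. Heating ketone 7 in the same way should give 1-[5,7-bis(benzyloxy)-2,2-dimethyl-2H-chromen-6-yl]ethanone F2. Claisen–Schmidt condensation of F2 with F1 (KOH, EtOH/THF, rt) should give (2E)-1-[5,7-bis(benzyloxy)-2,2-dimethyl-2H-chromen-6-yl]-3-(2,2-dimethyl-2H-chromen-6-yl)prop-2-en-1-one F3. Hydrogenation over Pd/C (H2, EtOAc/MeOH) then saturates the enone and both chromene double bonds and removes both benzyl ethers to give 16.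

Step 5. Boron coordination to the carbonyl crowded by two ortho benzyloxy groups may be slow, so that hydroboration of the terminal alkynes or 1,2-reduction competes with conjugate hydride delivery. The fallback forms the CH2–CH2 bond by enolate alkylation instead of condensation and reduction. It sets out from 3 and 7 and comes back at 11. Aldehyde 3 is reduced (NaBH4, MeOH, 0 °C) to [4-[(2-methylbut-3-yn-2-yl)oxy]phenyl]methanol F4. This is converted under neutral Appel conditions (CBr4, PPh3, CH2Cl2, 0 °C) into 1-(bromomethyl)-4-[(2-methylbut-3-yn-2-yl)oxy]benzene F5, which is used fresh. The lithium enolate of 7 (LiN(SiMe3)2, THF, −78 °C, slight excess of enolate to limit double alkylation) is alkylated with F5 to give 11.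

Step 2. More than one hydroxyl may be alkylated, and the electron-rich nucleus may be C-propargylated by the electrophilic copper intermediate. The fallback differentiates the para oxygen with a fast, stoichiometrically controlled acetal formation and propargylates only when a single phenol is left. It sets out from 4 and comes back at 7. Compound 4 with chloromethyl methyl ether (1.0 equiv) and iPr2NEt in CH2Cl2 at 0 °C should give 1-[2,6-dihydroxy-4-(methoxymethoxy)phenyl]ethanone F6. Benzylation (BnBr, Cs2CO3, DMF) should give 1-[2,6-bis(benzyloxy)-4-(methoxymethoxy)phenyl]ethanone F7. Acetal cleavage (HCl, MeOH, 40 °C) should give 1-[2,6-bis(benzyloxy)-4-hydroxyphenyl]ethanone F8. Its only free hydroxyl is then etherified with 2 (DBU, CuCl2·2H2O cat., MeCN, 0 °C) to give 7.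

**Further compounds**

F1 | step 6 | 2,2-dimethyl-2H-chromene-6-carbaldehyde | CC1(C)C=Cc2cc(C=O)ccc2O1
F2 | step 6 | 1-[5,7-bis(benzyloxy)-2,2-dimethyl-2H-chromen-6-yl]ethanone | CC(=O)c1c(OCc2ccccc2)cc2OC(C)(C)C=Cc2c1OCc1ccccc1
F3 | step 6 | (2E)-1-[5,7-bis(benzyloxy)-2,2-dimethyl-2H-chromen-6-yl]-3-(2,2-dimethyl-2H-chromen-6-yl)prop-2-en-1-one | CC1(C)C=Cc2cc(/C=C/C(=O)c3c(OCc4ccccc4)cc4OC(C)(C)C=Cc4c3OCc3ccccc3)ccc2O1
F4 | step 5 | [4-[(2-methylbut-3-yn-2-yl)oxy]phenyl]methanol | C#CC(C)(C)Oc1ccc(CO)cc1
F5 | step 5 | 1-(bromomethyl)-4-[(2-methylbut-3-yn-2-yl)oxy]benzene | C#CC(C)(C)Oc1ccc(CBr)cc1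
F6 | step 2 | 1-[2,6-dihydroxy-4-(methoxymethoxy)phenyl]ethanone | CC(=O)c1c(O)cc(OCOC)cc1O
F7 | step 2 | 1-[2,6-bis(benzyloxy)-4-(methoxymethoxy)phenyl]ethanone | CC(=O)c1c(OCc2ccccc2)cc(OCOC)cc1OCc1ccccc1
F8 | step 2 | 1-[2,6-bis(benzyloxy)-4-hydroxyphenyl]ethanone | CC(=O)c1c(OCc2ccccc2)cc(O)cc1OCc1ccccc1
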